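The runs are calculated on assumed constants; scatter was added.

Follow the substrate rather than the target, and replace its falling curve by one mean constant, since what has reacted counts every species the substrate has gone into.

| setting | theta | Saturday's | Tuesday's |
|---|---|---|---|
| substrate | 0.010 M | 0.010 M | 0.010 M |
| reagent | 0.011 M | 0.0110 M | 0.0170 M |
| free catalyst | 38 µM | 57 µM | 57 µM |
| remark | run made earlier |  |  |
| time |  | 5.0 h | 5.0 h |

theta run (percent of the substrate charged)

| time / min | substrate / % | target / % |
|---|---|---|
| 5.00 | 98.7 | 0.2 |
| 10.0 | 97.2 | 2.1 |
| 15.0 | 96.9 | 2.1 |
| 30.0 | 92.3 | 5.0 |
| 60.0 | 86.0 | 9.8 |

(readings scatter by 0.5 percentage points)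

- part of the substrate that has reacted at the end, Saturday's
- part of the substrate that has reacted at the end, Tuesday's
- what raising the concentration of reagent from its lowest to its highest value here does to the part of the substrate that has reacted (changes below 5 percentage points count as none) (no change / it rises / it falls)

- amounts and yields of released group count idle adduct too
- what may be going on: substrate + released group <-> idle adduct; released group -> by-product carried off; catalyst intermediate B <-> released group + catalyst intermediate C; reagent + free catalyst -> catalyst intermediate A; reagent + target -> over-reaction product; catalyst intermediate C <-> free catalyst + target; substrate + catalyst intermediate A -> catalyst intermediate B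
- what has gone from substrate into another species counts as reacted, even if it can come back
- no earlier run changes the charge of free catalyst; that part of a forecast is a guess

In the first instants the catalyst can hold hardly any of the substrate: in the theta run c(free catalyst) is 0.380% of c(substrate). Each catalyst unit must therefore turn over repeatedly: the target read at 60.0 min amounts to about 25.8 catalyst charges. At that reading the substrate has lost 14 percentage points and the target stands at 9.8%. The gap of 4.2 points is more than the catalyst could hold, so the target undercounts what has reacted.

For the middle of the run, take the logarithm of charged over remaining substrate, divided by time. The theta run gives 0.151 h⁻¹ for this mean pseudo-first-order constant. Scaled by the catalyst charge, which is a guess, Saturday's has 0.226 h⁻¹, so this reckoning gives 67.7% reacted by 5.0 h. A straight line at the mean rate of the theta run up to its last reading, scaled the same way, reaches 105%, past the charge, so the curve must bend towards the end.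

The theta run has one reagent level. If the constant ignores reagent, Tuesday's stays at 67.7%; if it scales with c(reagent), Tuesday's reaches 82.6%. This reckoning leans to the upper figure.

The forecast gives 71% and 84%, a little apart from these figures, and says of the reagent effect that it rises: “This is a guess; I lean towards a rise”.

The flask gives 71.8% and 82.9%, and it rises by 11 points.

    substrate + released group ⇌ idle adduct, settled at all times (K = 62.0 M⁻¹)
    released group → by-product carried off (k = 0.427 h⁻¹)
    catalyst intermediate B ⇌ released group + catalyst intermediate C (K = 0.700 M, k = 145 h⁻¹)
    reagent + free catalyst → catalyst intermediate A (k = 12800 M⁻¹ h⁻¹)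
    reagent + target → over-reaction product (k = 31.4 M⁻¹ h⁻¹)
    catalyst intermediate C ⇌ free catalyst + target (K = 0.544 M, k = 47.9 h⁻¹)
    substrate + catalyst intermediate A → catalyst intermediate B (k = 4.66 × 10⁵ M⁻¹ h⁻¹)

Saturday's own mean constant is 0.254 h⁻¹, larger than the 0.226 h⁻¹ carried from the theta run. A neighbouring flask, charged like Tuesday's but with 0.010 M of reagent, takes this constant scaled by its reagent, 0.230 h⁻¹, which gives 68.3% reacted by 5.0 h. That neighbouring flask gives 68.9%.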